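TBSO = tert-butyldimethylsilyloxy. Ring and atom labels (ring D: O1–C2–C3–C3a=C7a; ring F: the fused 2-pyranone; ring P: the pendant hydroxypyranone) are used throughout.

## The problem

Target 21 is a 2,3-dihydro-4H-furo[3,2-c]pyran-4-one. Dihydrofuran ring D shares the C3a=C7a bond with 2-pyranone ring F, which carries an (E)-3,4-dihydroxystyryl arm on C6; C2 bears a catechol ring and C3 bears ring P, a 4-hydroxy-2-pyranone joined through its C6. The only stereocentres are C2 and C3, trans and (2R,3R). C3–H is flanked by C3a and by ring P (earlier, by a carbonyl group) and can be exchanged, so C3 may be left to thermodynamic control and will follow C2; C2 has no exchangeable hydrogen and must be set in absolute terms. C2–O1 is the weak bond: it is a para-oxygenated benzylic ether of a vinylogous acid, so strong Lewis or Brønsted acids ionise it, a carbanion at C3 can expel O1, and once the para phenol is free, base opens it through a quinone methide. Beside it stand two air-sensitive catechols, two lactones that do not survive prolonged hydroxide or alkoxide, an acidic and nucleophilic ring P, and a styryl olefin that forbids hydrogenolysis. These limits point to phenol protection that leaves with buffered fluoride and to a late, nearly base-free construction of ring P. The enabling feature is the 1,5 relationship inside ring D: C2 is benzylic and bound to O1, O1 sits on C7a and C3 on the neighbouring C3a, so a carbene centred on C3 lies five atoms from a benzylic hydrogen of a 4-O-benzyl ether and can close ring D by C–H insertion.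

## Retrosynthesis

**21 ⇒ 20.** The last cut removes four O–Si bonds. Silyl ethers are preferred to methyl ethers because the boron trihalides that cleave aryl methyl ethers are the reagents most likely to ionise C2–O1. Buffered fluoride touches neither that bond nor the lactones. The price is that every step after the silyl groups enter must avoid hydroxide and alkoxide, which shapes the cuts below. Ring P needs no protection because it is formed in the preceding step.

**20 ⇒ 19 ⇒ 16 + 17.** Ring P is cut at its lactone C–O bond and at the bond between the carbon on C3 and the next ring carbon. This leads through 3,5-diketo ester 19 to carboxylic acid 16 and diene 17, a silylated equivalent of the acetoacetate dianion. Condensing a C3 ester with the free dianion was set aside: the dianion would deprotonate C3–H instead of adding. Acid chloride 18 and 17 combine without any base, and lactonisation of 19 needs one equivalent of an amidine. The precursor is simpler by one heterocycle and four carbons.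

**16 ⇒ 15 ⇒ 14.** The acid is traced to trichloroethyl ester 15, because reductive cleavage with zinc frees the acid without hydroxide. Ester 15 is traced to its C3 epimer 14. Trans is the more stable arrangement, so catalytic base should turn the kinetic cis product of ring closure into 15 while C2 stays untouched.

**14 ⇒ 13 (key cut).** Cutting C2–C3 opens ring D and removes both stereocentres; 13 is achiral, with a diazo ester on pyranone C3 and a benzyl ether on O4. Neighbouring cuts were weighed:
- Cutting O1–C7a or C3–C3a leaves open-chain or ring-expanded precursors that must already hold the stereocentres.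
- The oxidative union of two molecules of 6 would give the skeleton of 20 in one step, but as a racemate.

The carbenoid cut is the only one in which a catalyst sets C2 in the ring-forming event. The forward reaction must pick one of two enantiotopic benzylic hydrogens and ignore the styryl olefin, the silyl ethers and the lactone.

**13 ⇒ 8 + 12.** The bond between pyranone C3 and the diazo carbon is cut. A zerovalent palladium catalyst couples iodide 8 with diazoacetate 12 and keeps the diazo group. This is preferred to diazo transfer onto a pyranonylacetate, which needs a stronger base and a separate C–C bond construction. Diazoacetate 12 comes from 9 and 10 through bromoacetate 11.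

**8 ⇒ 7 + 3, 7 ⇒ 6.** The O–CH2 bond is made by Mitsunobu etherification, which is neutral and selective for O4. The C–I bond is made by electrophilic iodination of free hydroxypyranone 6, where C3 is at its most nucleophilic; hence iodination precedes etherification.

**6 ⇒ 4 + 2 (through 5); 2 and 3 ⇐ 1.** The styryl olefin is cut to the lateral dianion of 4 and aldehyde 2, with dehydration of adduct 5. This is done first, for two reasons. After ring D exists, the 6-methyl group would compete with C3–H for base. The usual alkoxide-mediated condensation of methylpyranones would also strip aryl silyl ethers. Aldehyde 2 and alcohol 3 both come from 1.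

## Roads not taken

**Alternative 1:** Ring F is cut at C6–C7 and O5–C4. This leaves dihydrofuran ester A2, which already holds ring D and both stereocentres with a silyl alkyne on C3 as placeholder for ring P, and cinnamoyl N-methoxy-N-methylamide A3. In the forward step LiN(iPr)2 forms the extended dienolate at the 2-methyl group of A2; acylation by A3 and lactonisation give A1 with ring F and its styryl arm.
- Merits: the step is convergent, the styryl arm arrives intact, no diazo compound is handled, and C3 carries no carbonyl group during the base step. In these respects it is better than the chosen plan.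
- Weak points: A2 needs its own enantioselective synthesis of a trans-4-alkynyl-5-aryl dihydrofuran. The alkyne must later be turned into ring P over several steps through a propargylic C3–H that isomerises easily. The methyl ethers end in a boron trihalide deprotection.
- Against this, the chosen plan sets C2 by catalyst in the ring-forming step, carries C3 at the oxidation level ring P needs, and ends with fluoride.

**Alternative 2:** Ring D is cut at O1–C7a. Open-chain carbinol A5 holds every carbon and both stereocentres. KOtBu forms the C2 alkoxide, which adds to C7a of the 4-methoxypyranone and expels methoxide to give penta-O-methyl compound A4.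
- Merits: ring closure comes last, both centres are retained, and on paper the endgame is the shortest of all; it needs no epimerisation step. Here it is better than the chosen plan.
- Weak points: A5 is a beta-hydroxy compound whose carbanion partner is flanked by two pyranones, so the alkoxide can undergo retro-aldol cleavage and scramble both centres. The alkoxide can also attack the lactone carbonyls. A4 needs cleavage of five methyl ethers, one on ring P, under conditions that threaten C2–O1.
- Against this, the chosen plan forms the C–C bond irreversibly under catalyst control and avoids strong acid at the end.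

**Alternative 3:** The C3–C3a bond is made by rearrangement. Flavanone-like dione A7 is oxidised with PhI(OAc)2 and H2SO4 in trimethyl orthoformate; C3a migrates from the ketone carbon to the alpha carbon, the six-membered ring contracts to ring D and the ketone carbon becomes the ester of A6.
- Merits: the shift delivers the trans ester directly, with cheap reagents and no diazo or rhodium chemistry. In directness of the C3 configuration it is better than the chosen plan.
- Weak points: the single stereocentre of A7 is a beta-aryloxy ketone centre that racemises by reversible ring opening, and it still needs an asymmetric synthesis. Strong acid with an electron-rich 2-aryl group invites the competing aryl shift and dehydrogenation. A6 still carries a 6-methyl group that must be condensed next to an acidic C3–H, and methyl ethers.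
- Against this, the chosen plan creates C2 only when ring D closes, in a product where C2 can no longer racemise by ring opening under neutral conditions, and has the styryl arm in place beforehand.

Key step: step 8

Assumption: the sense of induction of Rh2(S-PTTL)4 is carried over from ortho-benzyloxy aryldiazoacetates, where it gives the (2R,3S)-cis ester; should the pyranonyl donor reverse it, Rh2(R-PTTL)4 is substituted and nothing else changes.

## Route

Step 1
Reactants: 1 3,4-dihydroxybenzaldehyde
Product: 2 3,4-bis(TBSO)benzaldehyde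
Conditions: TBSCl (2.4 equiv), imidazole (5 equiv), DMF, 0 °C → rt
Reagents that add atoms: tert-butyldimethylsilyl chloride (TBSCl), CC(C)(C)[Si](C)(C)Cl
Why: Routine O-silylation of both phenols with imidazole as base and silyl-transfer agent; the aldehyde is not affected and no stereocentre is involved.

Step 2
Reactants: 2 3,4-bis(TBSO)benzaldehyde
Product: 3 [3,4-bis(TBSO)phenyl]methanol
Conditions: NaBH4, THF–MeOH (10:1), 0 °C, short reaction time
Reagents that add atoms: none
Why: Hydride reduction of an aromatic aldehyde; low temperature and little methanol should keep the aryl silyl ethers from methanolysis.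

Step 3
Reactants: 4 4-hydroxy-6-methyl-2H-pyran-2-one; 2 3,4-bis(TBSO)benzaldehyde
Product: 6 6-{(E)-2-[3,4-bis(TBSO)phenyl]ethenyl}-4-hydroxy-2H-pyran-2-one, via hydroxyethyl aldol adduct 5 (not isolated)
Conditions: LiN(iPr)2 (2.3 equiv), THF–DMPU, −78 °C; 2, −78 → −30 °C; aq. NH4Cl; crude 5, TsOH·H2O (10 mol %), toluene (0.02 M), 70 °C
Reagents that add atoms: none
Why: Two equivalents of amide base give the O,C-dianion of 4, which adds to the non-enolisable aldehyde through the 6-methyl carbon (lateral vinylogous aldol addition); acid-catalysed dehydration of the para-silyloxybenzylic alcohol at high dilution should then give the conjugated olefin, E by thermodynamic control.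

Step 4
Reactants: 6 6-{(E)-2-[3,4-bis(TBSO)phenyl]ethenyl}-4-hydroxy-2H-pyran-2-one
Product: 7 6-{(E)-2-[3,4-bis(TBSO)phenyl]ethenyl}-4-hydroxy-3-iodo-2H-pyran-2-one
Conditions: NIS (1.05 equiv), MeCN, 0 °C, dark
Reagents that add atoms: N-iodosuccinimide (NIS), O=C1CCC(=O)N1I
Why: Electrophilic iodination; C3 is the central carbon of a cyclic 1,3-dicarbonyl enol and far more nucleophilic than the silyloxyarenes or the pyranone-conjugated olefin.

Step 5
Reactants: 7 6-{(E)-2-[3,4-bis(TBSO)phenyl]ethenyl}-4-hydroxy-3-iodo-2H-pyran-2-one; 3 [3,4-bis(TBSO)phenyl]methanol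
Product: 8 4-{[3,4-bis(TBSO)phenyl]methoxy}-6-{(E)-2-[3,4-bis(TBSO)phenyl]ethenyl}-3-iodo-2H-pyran-2-one
Conditions: PPh3, DIAD, THF, 0 °C → rt
Reagents that add atoms: none
Why: Mitsunobu etherification of an acidic hydroxypyranone with a primary benzylic alcohol; 4-hydroxy-2-pyranones are alkylated on O4 under these neutral conditions, giving the 4-alkoxy-2-pyranone and not the 2-alkoxy-4-pyranone.

Step 6
Reactants: 9 2,2,2-trichloroethanol; 10 bromoacetyl bromide
Product: 12 2,2,2-trichloroethyl 2-diazoacetate, via 2,2,2-trichloroethyl bromoacetate 11 (not isolated)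
Conditions: NaHCO3, MeCN, 0 °C; then TsNHNHTs (2 equiv), DBU (5 equiv), THF, 0 °C
Reagents that add atoms: N,N'-ditosylhydrazine, Cc1ccc(cc1)S(=O)(=O)NNS(=O)(=O)c1ccc(C)cc1
Why: O-acylation gives the bromoacetate; N-alkylation of the bis-sulfonylhydrazine and two base-induced sulfinate eliminations (Bamford–Stevens-type) then give the diazoacetate, a standard preparation of diazoacetic esters from alcohols.

Step 7
Reactants: 8 4-{[3,4-bis(TBSO)phenyl]methoxy}-6-{(E)-2-[3,4-bis(TBSO)phenyl]ethenyl}-3-iodo-2H-pyran-2-one; 12 2,2,2-trichloroethyl 2-diazoacetate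
Product: 13 2,2,2-trichloroethyl 2-diazo-2-[4-{[3,4-bis(TBSO)phenyl]methoxy}-6-{(E)-2-[3,4-bis(TBSO)phenyl]ethenyl}-2-oxo-2H-pyran-3-yl]acetate
Conditions: 12 (1.5 equiv), Pd(PPh3)4 (10 mol %), Ag2CO3 (0.5 equiv), Et3N (1.3 equiv), toluene, rt
Reagents that add atoms: none
Why: Zerovalent-palladium-catalysed cross-coupling of an sp2 iodide with the C–H bond of an acceptor diazo compound, known for aryl and vinyl iodides and for trichloroethyl diazoacetate; oxidative addition at the 3-iodopyranone, silver-assisted deprotonative transfer of the diazoacetate and reductive elimination keep the diazo group at room temperature.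

Step 8
Reactants: 13 2,2,2-trichloroethyl 2-diazo-2-[4-{[3,4-bis(TBSO)phenyl]methoxy}-6-{(E)-2-[3,4-bis(TBSO)phenyl]ethenyl}-2-oxo-2H-pyran-3-yl]acetate
Product: 14 2,2,2-trichloroethyl (2R,3S)-2-[3,4-bis(TBSO)phenyl]-6-{(E)-2-[3,4-bis(TBSO)phenyl]ethenyl}-4-oxo-2,3-dihydro-4H-furo[3,2-c]pyran-3-carboxylate (cis)
Conditions: Rh2(S-PTTL)4 (2 mol %), toluene, 4 Å MS, −60 °C, 13 added over 2 h
Reagents that add atoms: none
Why: Rh2(S-PTTL)4, the divalent rhodium dimer bridged by four N-phthaloyl-(S)-tert-leucinates, expels N2 from 13 to give an electrophilic donor/acceptor carbenoid whose carbon (future C3) takes one benzylic ether hydrogen in a concerted, asynchronous three-centre transition state and forms C2–C3 in the same event. The closest known reaction is the enantioselective intramolecular C–H insertion of ortho-benzyloxy aryldiazoacetates to cis-2-aryl-2,3-dihydrobenzofuran-3-carboxylates with this catalyst; here the 4-alkoxy-2-pyranon-3-yl ring takes the place of the donor arene. Ring D closes as a 1,5-insertion through a five-membered transition state made of the carbenoid carbon, C3a, C7a, O1 and the benzylic carbon. C2 is set by the chiral carboxylate ligands, which distinguish the two enantiotopic benzylic hydrogens; in the benzofuran series the S catalyst gives the 2R configuration needed here. C3 is set relative to C2 by the geometry of the insertion, which places ester and aryl cis, and this is of no lasting consequence because step 9 equilibrates it. The step needs chemoselectivity for the 1,5 C–H bond over carbene dimerisation, arene cyclopropanation and attack on the styryl olefin: the C–H bond is benzylic, alpha to oxygen and on an electron-rich arene, slow addition keeps the diazo concentration low, and a trans-1,2-disubstituted olefin conjugated to the pyranone is a poor partner for a bulky donor/acceptor carbenoid and is out of intramolecular reach. Silyl ethers, trichloroethyl ester and lactone should be inert to the catalyst at −60 °C.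

Step 9
Reactants: 14 2,2,2-trichloroethyl (2R,3S)-2-[3,4-bis(TBSO)phenyl]-6-{(E)-2-[3,4-bis(TBSO)phenyl]ethenyl}-4-oxo-2,3-dihydro-4H-furo[3,2-c]pyran-3-carboxylate
Product: 15 2,2,2-trichloroethyl (2R,3R)-2-[3,4-bis(TBSO)phenyl]-6-{(E)-2-[3,4-bis(TBSO)phenyl]ethenyl}-4-oxo-2,3-dihydro-4H-furo[3,2-c]pyran-3-carboxylate (trans)
Conditions: DBU (0.2 equiv), CH2Cl2 (dry), 0 °C → rt
Reagents that add atoms: none
Why: Base-mediated epimerisation through the ester enolate, as known for cis-2-aryl-2,3-dihydrobenzofuran-3-carboxylates; the trans isomer with aryl and ester on opposite faces is thermodynamically preferred, and C2 has no acidic hydrogen, so C3 is corrected to R under the control of C2.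

Step 10
Reactants: 15 2,2,2-trichloroethyl (2R,3R)-2-[3,4-bis(TBSO)phenyl]-6-{(E)-2-[3,4-bis(TBSO)phenyl]ethenyl}-4-oxo-2,3-dihydro-4H-furo[3,2-c]pyran-3-carboxylate
Product: 16 (2R,3R)-2-[3,4-bis(TBSO)phenyl]-6-{(E)-2-[3,4-bis(TBSO)phenyl]ethenyl}-4-oxo-2,3-dihydro-4H-furo[3,2-c]pyran-3-carboxylic acid
Conditions: Zn dust, AcOH–THF (1:4), rt
Reagents that add atoms: none
Why: Reductive beta-elimination of the trichloroethyl group frees the acid under weakly acidic conditions, so the aryl silyl ethers, both lactone-type carbonyls and the C3 configuration are not exposed to hydroxide.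

Step 11
Reactants: 16 (2R,3R)-2-[3,4-bis(TBSO)phenyl]-6-{(E)-2-[3,4-bis(TBSO)phenyl]ethenyl}-4-oxo-2,3-dihydro-4H-furo[3,2-c]pyran-3-carboxylic acid; 17 1-methoxy-1,3-bis(trimethylsilyloxy)buta-1,3-diene
Product: 19 methyl 5-[(2R,3R)-2-[3,4-bis(TBSO)phenyl]-6-{(E)-2-[3,4-bis(TBSO)phenyl]ethenyl}-4-oxo-2,3-dihydro-4H-furo[3,2-c]pyran-3-yl]-3,5-dioxopentanoate, via acid chloride 18 (not isolated)
Conditions: 1-chloro-N,N,2-trimethylprop-1-en-1-amine (1.2 equiv), CH2Cl2, 0 °C → rt; then 17 (2 equiv), −78 → 20 °C; aq. NH4Cl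
Reagents that add atoms: none
Why: The chloroenamine makes the acid chloride without acid or base, and the terminal carbon of the bis-silyl dienol ether, a masked acetoacetate dianion, is C-acylated by acid chlorides without added base (Mukaiyama-type acylation) to give the 3,5-dioxo ester after hydrolysis; no enolate is formed at C3, so the trans configuration should persist.

Step 12
Reactants: 19 methyl 5-[(2R,3R)-2-[3,4-bis(TBSO)phenyl]-6-{(E)-2-[3,4-bis(TBSO)phenyl]ethenyl}-4-oxo-2,3-dihydro-4H-furo[3,2-c]pyran-3-yl]-3,5-dioxopentanoate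
Product: 20 (2R,3R)-2-[3,4-bis(TBSO)phenyl]-6-{(E)-2-[3,4-bis(TBSO)phenyl]ethenyl}-3-(4-hydroxy-2-oxo-2H-pyran-6-yl)-2,3-dihydro-4H-furo[3,2-c]pyran-4-one
Conditions: DBU (1.1 equiv), toluene, rt → 40 °C; then aq. citric acid
Reagents that add atoms: none
Why: The enol oxygen of the 5-ketone attacks the methyl ester (lactonisation of a 3,5-diketo ester, a known amidine-mediated route to 6-substituted 4-hydroxy-2-pyranones) with loss of methanol; one equivalent of DBU is consumed by the acidic diketone and product, so no free base remains to attack silyl ethers, and trans stays the favoured arrangement at C3.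

Step 13
Reactants: 20 (2R,3R)-2-[3,4-bis(TBSO)phenyl]-6-{(E)-2-[3,4-bis(TBSO)phenyl]ethenyl}-3-(4-hydroxy-2-oxo-2H-pyran-6-yl)-2,3-dihydro-4H-furo[3,2-c]pyran-4-one
Product: 21 (2R,3R)-2-(3,4-dihydroxyphenyl)-6-[(E)-2-(3,4-dihydroxyphenyl)ethenyl]-3-(4-hydroxy-2-oxo-2H-pyran-6-yl)-2,3-dihydro-4H-furo[3,2-c]pyran-4-one
Conditions: HF·pyridine, pyridine, THF, 0 °C → rt, argon; Me3SiOMe quench
Reagents that add atoms: none
Why: Fluoride cleaves the four aryl O–Si bonds (desilylation); the pyridine-buffered, weakly acidic medium generates no phenoxide para to C2 that could open ring D through a quinone methide, and lactones, olefin and both stereocentres are not affected.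

## Compound list

1 | 3,4-dihydroxybenzaldehyde | O=Cc1ccc(O)c(O)c1 | starting material
2 | 3,4-bis(tert-butyldimethylsilyloxy)benzaldehyde | O=Cc1ccc(O[Si](C)(C)C(C)(C)C)c(O[Si](C)(C)C(C)(C)C)c1 | intermediate
3 | [3,4-bis(tert-butyldimethylsilyloxy)phenyl]methanol | OCc1ccc(O[Si](C)(C)C(C)(C)C)c(O[Si](C)(C)C(C)(C)C)c1 | intermediate
4 | 4-hydroxy-6-methyl-2H-pyran-2-one | Cc1cc(O)cc(=O)o1 | starting material
5 | 6-{2-[3,4-bis(TBSO)phenyl]-2-hydroxyethyl}-4-hydroxy-2H-pyran-2-one (racemic aldol adduct, not isolated) | O=c1cc(O)cc(CC(O)c2ccc(O[Si](C)(C)C(C)(C)C)c(O[Si](C)(C)C(C)(C)C)c2)o1 | intermediate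
6 | 6-{(E)-2-[3,4-bis(TBSO)phenyl]ethenyl}-4-hydroxy-2H-pyran-2-one | O=c1cc(O)cc(/C=C/c2ccc(O[Si](C)(C)C(C)(C)C)c(O[Si](C)(C)C(C)(C)C)c2)o1 | intermediate
7 | 6-{(E)-2-[3,4-bis(TBSO)phenyl]ethenyl}-4-hydroxy-3-iodo-2H-pyran-2-one | O=c1oc(/C=C/c2ccc(O[Si](C)(C)C(C)(C)C)c(O[Si](C)(C)C(C)(C)C)c2)cc(O)c1I | intermediate
8 | 4-{[3,4-bis(TBSO)phenyl]methoxy}-6-{(E)-2-[3,4-bis(TBSO)phenyl]ethenyl}-3-iodo-2H-pyran-2-one | O=c1oc(/C=C/c2ccc(O[Si](C)(C)C(C)(C)C)c(O[Si](C)(C)C(C)(C)C)c2)cc(OCc2ccc(O[Si](C)(C)C(C)(C)C)c(O[Si](C)(C)C(C)(C)C)c2)c1I | intermediate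
9 | 2,2,2-trichloroethanol | OCC(Cl)(Cl)Cl | starting material
10 | bromoacetyl bromide | BrCC(Br)=O | starting material
11 | 2,2,2-trichloroethyl bromoacetate (not isolated) | BrCC(=O)OCC(Cl)(Cl)Cl | intermediate
12 | 2,2,2-trichloroethyl 2-diazoacetate | ClC(Cl)(Cl)COC(=O)C=[N+]=[N-] | intermediate
13 | 2,2,2-trichloroethyl 2-diazo-2-[4-{[3,4-bis(TBSO)phenyl]methoxy}-6-{(E)-2-[3,4-bis(TBSO)phenyl]ethenyl}-2-oxo-2H-pyran-3-yl]acetate | ClC(Cl)(Cl)COC(=O)C(=[N+]=[N-])c1c(OCc2ccc(O[Si](C)(C)C(C)(C)C)c(O[Si](C)(C)C(C)(C)C)c2)cc(/C=C/c2ccc(O[Si](C)(C)C(C)(C)C)c(O[Si](C)(C)C(C)(C)C)c2)oc1=O | intermediate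
14 | 2,2,2-trichloroethyl (2R,3S)-2-[3,4-bis(TBSO)phenyl]-6-{(E)-2-[3,4-bis(TBSO)phenyl]ethenyl}-4-oxo-2,3-dihydro-4H-furo[3,2-c]pyran-3-carboxylate (cis) | ClC(Cl)(Cl)COC(=O)[C@H]1c2c(cc(/C=C/c3ccc(O[Si](C)(C)C(C)(C)C)c(O[Si](C)(C)C(C)(C)C)c3)oc2=O)O[C@H]1c1ccc(O[Si](C)(C)C(C)(C)C)c(O[Si](C)(C)C(C)(C)C)c1 | intermediate
15 | 2,2,2-trichloroethyl (2R,3R)-2-[3,4-bis(TBSO)phenyl]-6-{(E)-2-[3,4-bis(TBSO)phenyl]ethenyl}-4-oxo-2,3-dihydro-4H-furo[3,2-c]pyran-3-carboxylate (trans) | ClC(Cl)(Cl)COC(=O)[C@@H]1c2c(cc(/C=C/c3ccc(O[Si](C)(C)C(C)(C)C)c(O[Si](C)(C)C(C)(C)C)c3)oc2=O)O[C@H]1c1ccc(O[Si](C)(C)C(C)(C)C)c(O[Si](C)(C)C(C)(C)C)c1 | intermediate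
16 | (2R,3R)-2-[3,4-bis(TBSO)phenyl]-6-{(E)-2-[3,4-bis(TBSO)phenyl]ethenyl}-4-oxo-2,3-dihydro-4H-furo[3,2-c]pyran-3-carboxylic acid | OC(=O)[C@@H]1c2c(cc(/C=C/c3ccc(O[Si](C)(C)C(C)(C)C)c(O[Si](C)(C)C(C)(C)C)c3)oc2=O)O[C@H]1c1ccc(O[Si](C)(C)C(C)(C)C)c(O[Si](C)(C)C(C)(C)C)c1 | intermediate
17 | 1-methoxy-1,3-bis(trimethylsilyloxy)buta-1,3-diene | COC(O[Si](C)(C)C)=CC(=C)O[Si](C)(C)C | starting material
18 | (2R,3R)-2-[3,4-bis(TBSO)phenyl]-6-{(E)-2-[3,4-bis(TBSO)phenyl]ethenyl}-4-oxo-2,3-dihydro-4H-furo[3,2-c]pyran-3-carbonyl chloride (not isolated) | ClC(=O)[C@@H]1c2c(cc(/C=C/c3ccc(O[Si](C)(C)C(C)(C)C)c(O[Si](C)(C)C(C)(C)C)c3)oc2=O)O[C@H]1c1ccc(O[Si](C)(C)C(C)(C)C)c(O[Si](C)(C)C(C)(C)C)c1 | intermediate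
19 | methyl 5-[(2R,3R)-2-[3,4-bis(TBSO)phenyl]-6-{(E)-2-[3,4-bis(TBSO)phenyl]ethenyl}-4-oxo-2,3-dihydro-4H-furo[3,2-c]pyran-3-yl]-3,5-dioxopentanoate | COC(=O)CC(=O)CC(=O)[C@@H]1c2c(cc(/C=C/c3ccc(O[Si](C)(C)C(C)(C)C)c(O[Si](C)(C)C(C)(C)C)c3)oc2=O)O[C@H]1c1ccc(O[Si](C)(C)C(C)(C)C)c(O[Si](C)(C)C(C)(C)C)c1 | intermediate
20 | (2R,3R)-2-[3,4-bis(TBSO)phenyl]-6-{(E)-2-[3,4-bis(TBSO)phenyl]ethenyl}-3-(4-hydroxy-2-oxo-2H-pyran-6-yl)-2,3-dihydro-4H-furo[3,2-c]pyran-4-one | O=c1cc(O)cc([C@@H]2c3c(cc(/C=C/c4ccc(O[Si](C)(C)C(C)(C)C)c(O[Si](C)(C)C(C)(C)C)c4)oc3=O)O[C@H]2c2ccc(O[Si](C)(C)C(C)(C)C)c(O[Si](C)(C)C(C)(C)C)c2)o1 | intermediate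
21 | (2R,3R)-2-(3,4-dihydroxyphenyl)-6-[(E)-2-(3,4-dihydroxyphenyl)ethenyl]-3-(4-hydroxy-2-oxo-2H-pyran-6-yl)-2,3-dihydro-4H-furo[3,2-c]pyran-4-one | O=c1cc(O)cc([C@@H]2c3c(cc(/C=C/c4ccc(O)c(O)c4)oc3=O)O[C@H]2c2ccc(O)c(O)c2)o1 | target

## Step count and least certain steps

Total step count: 13. Longest linear sequence: 11 steps (1 → 2 → 6 → 7 → 8 → 13 → 14 → 15 → 16 → 19 → 20 → 21; steps 1, 3, 4, 5, 7, 8, 9, 10, 11, 12, 13). Steps 2 and 6 are side branches.

**Step 8 (key step).** The most likely failure is erosion of enantio- and chemoselectivity. The donor is a pyranone enol ether and not a benzene ring, so the carbenoid may discriminate the two benzylic hydrogens less well. The vinylogous diazo group may cyclise onto the ring double bond before the catalyst engages it. A slow reaction of the bulky substrate at low temperature would favour carbene dimerisation.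
Fallback: the skeleton is assembled by oxidative radical annulation. Hydroxypyranone 6 is oxidised with Mn(OAc)3 in AcOH (or with (NH4)2Ce(NO3)6 and NaHCO3 in MeCN). The C3 radical of one molecule adds to the styryl olefin of a second at the carbon next to the pyranone, and the benzylic radical is oxidised and captured by O4. This known type of 1,3-dicarbonyl/styrene annulation should give the racemic trans dimer F1. F1 is resolved by preparative chromatography on a chiral stationary phase to give 20. The fallback sets out from 6 and returns at 20; it gives up catalytic control of C2, loses half the material and risks over-oxidation.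

**Step 7.** The most likely failure is slow oxidative addition and diazo transfer at an iodide flanked by a carbonyl group and a bulky benzyloxy group, with palladium-carbene decomposition of the diazoacetate taking over.
Fallback: the diazo group is made by the Bamford–Stevens route. Iodide 8 undergoes iodine–magnesium exchange with iPrMgCl·LiCl at −40 °C. The pyranonyl Grignard reagent is acylated with bis(2,2,2-trichloroethyl) oxalate to give the alpha-keto ester F2. Condensation with tosylhydrazide gives the tosylhydrazone F3, and DBU eliminates sulfinate to give 13. The fallback sets out from 8 and returns at 13.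

**Step 9.** The most likely failure is beta-elimination of O1 from the C3 ester enolate. This opens ring D to an achiral arylidene ester and erases C2; the risk is raised by the good vinylogous-carboxylate leaving group, although the in-ring geometry disfavours it.
Fallback: C3 is equilibrated without a carbanion. Cis ester 14 is cleaved with Zn in AcOH–THF to the cis acid F4. The chloroenamine of step 11 converts it into the cis acid chloride F5. Catalytic Et3N dehydrochlorinates F5 reversibly to the ketene F6, which is planar at C3, and hydrogen chloride returns to give the more stable trans acid chloride 18. The fallback sets out from 14 and returns at 18.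

**Step 11.** The most likely failure is sluggish C-acylation of the hindered acid chloride, with O-acylation of the diene or loss of hydrogen chloride to a ketene competing.
Fallback: the acyl group is transferred to a dioxinone enolate and ring P is closed thermally. Acid 16 is converted with 1H-benzotriazole and SOCl2 into the N-acylbenzotriazole F7. F7 acylates the lithium dienolate of 2,2,6-trimethyl-4H-1,3-dioxin-4-one (LiN(SiMe3)2, THF, −78 °C) to give the keto-dioxinone F8. Heating F8 in toluene at 110 °C expels acetone, and the acylketene is captured by the enol oxygen to give 20 directly. The fallback sets out from 16 and returns at 20.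

**Step 13.** The most likely failure is ring opening of ring D through a para-quinone methide if phenoxide builds up during desilylation, together with air oxidation of the free catechols during isolation.
Fallback: the phenols are unveiled through acetates. Compound 20 is treated with Bu4NF in the presence of excess Ac2O, so that each phenoxide is acetylated as it is released, giving the penta-acetate F9, which can be purified without special care. Near-neutral deacetylation with NH4OAc in aqueous methanol then gives 21. The fallback sets out from 20 and returns at 21.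

## Further compounds

F1 | step 8 | racemic trans dimer, rac-(2R*,3R*) form of 20 (relative configuration shown) | O=c1cc(O)cc([C@@H]2c3c(cc(/C=C/c4ccc(O[Si](C)(C)C(C)(C)C)c(O[Si](C)(C)C(C)(C)C)c4)oc3=O)O[C@H]2c2ccc(O[Si](C)(C)C(C)(C)C)c(O[Si](C)(C)C(C)(C)C)c2)o1
F2 | step 7 | 2,2,2-trichloroethyl 2-oxo-2-[4-{[3,4-bis(TBSO)phenyl]methoxy}-6-{(E)-2-[3,4-bis(TBSO)phenyl]ethenyl}-2-oxo-2H-pyran-3-yl]acetate | ClC(Cl)(Cl)COC(=O)C(=O)c1c(OCc2ccc(O[Si](C)(C)C(C)(C)C)c(O[Si](C)(C)C(C)(C)C)c2)cc(/C=C/c2ccc(O[Si](C)(C)C(C)(C)C)c(O[Si](C)(C)C(C)(C)C)c2)oc1=O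
F3 | step 7 | N-tosylhydrazone of F2 | Cc1ccc(cc1)S(=O)(=O)NN=C(C(=O)OCC(Cl)(Cl)Cl)c1c(OCc2ccc(O[Si](C)(C)C(C)(C)C)c(O[Si](C)(C)C(C)(C)C)c2)cc(/C=C/c2ccc(O[Si](C)(C)C(C)(C)C)c(O[Si](C)(C)C(C)(C)C)c2)oc1=O
F4 | step 9 | (2R,3S)-2-[3,4-bis(TBSO)phenyl]-6-{(E)-2-[3,4-bis(TBSO)phenyl]ethenyl}-4-oxo-2,3-dihydro-4H-furo[3,2-c]pyran-3-carboxylic acid (cis) | OC(=O)[C@H]1c2c(cc(/C=C/c3ccc(O[Si](C)(C)C(C)(C)C)c(O[Si](C)(C)C(C)(C)C)c3)oc2=O)O[C@H]1c1ccc(O[Si](C)(C)C(C)(C)C)c(O[Si](C)(C)C(C)(C)C)c1
F5 | step 9 | (2R,3S) cis acid chloride of F4 | ClC(=O)[C@H]1c2c(cc(/C=C/c3ccc(O[Si](C)(C)C(C)(C)C)c(O[Si](C)(C)C(C)(C)C)c3)oc2=O)O[C@H]1c1ccc(O[Si](C)(C)C(C)(C)C)c(O[Si](C)(C)C(C)(C)C)c1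
F6 | step 9 | ketene: 2-[3,4-bis(TBSO)phenyl]-6-{(E)-2-[3,4-bis(TBSO)phenyl]ethenyl}-3-(oxomethylidene)-2,3-dihydro-4H-furo[3,2-c]pyran-4-one, C2 configured as in 14 | O=C=C1c2c(cc(/C=C/c3ccc(O[Si](C)(C)C(C)(C)C)c(O[Si](C)(C)C(C)(C)C)c3)oc2=O)O[C@H]1c1ccc(O[Si](C)(C)C(C)(C)C)c(O[Si](C)(C)C(C)(C)C)c1
F7 | step 11 | (2R,3R)-3-(1H-benzotriazol-1-ylcarbonyl)-2-[3,4-bis(TBSO)phenyl]-6-{(E)-2-[3,4-bis(TBSO)phenyl]ethenyl}-2,3-dihydro-4H-furo[3,2-c]pyran-4-one | O=C(n1nnc2ccccc12)[C@@H]1c2c(cc(/C=C/c3ccc(O[Si](C)(C)C(C)(C)C)c(O[Si](C)(C)C(C)(C)C)c3)oc2=O)O[C@H]1c1ccc(O[Si](C)(C)C(C)(C)C)c(O[Si](C)(C)C(C)(C)C)c1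
F8 | step 11 | (2R,3R)-2-[3,4-bis(TBSO)phenyl]-6-{(E)-2-[3,4-bis(TBSO)phenyl]ethenyl}-3-[2-(2,2-dimethyl-4-oxo-4H-1,3-dioxin-6-yl)acetyl]-2,3-dihydro-4H-furo[3,2-c]pyran-4-one | CC1(C)OC(CC(=O)[C@@H]2c3c(cc(/C=C/c4ccc(O[Si](C)(C)C(C)(C)C)c(O[Si](C)(C)C(C)(C)C)c4)oc3=O)O[C@H]2c2ccc(O[Si](C)(C)C(C)(C)C)c(O[Si](C)(C)C(C)(C)C)c2)=CC(=O)O1
F9 | step 13 | penta-acetate of 21, (2R,3R) | O=c1cc(OC(C)=O)cc([C@@H]2c3c(cc(/C=C/c4ccc(OC(C)=O)c(OC(C)=O)c4)oc3=O)O[C@H]2c2ccc(OC(C)=O)c(OC(C)=O)c2)o1
A1 | alternative 1 | trans-2-(3,4-dimethoxyphenyl)-6-[(E)-3,4-dimethoxystyryl]-3-[(triisopropylsilyl)ethynyl]-2,3-dihydro-4H-furo[3,2-c]pyran-4-one | CC(C)[Si](C#C[C@@H]1c2c(cc(/C=C/c3ccc(OC)c(OC)c3)oc2=O)O[C@H]1c1ccc(OC)c(OC)c1)(C(C)C)C(C)C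
A2 | alternative 1 | methyl trans-5-(3,4-dimethoxyphenyl)-2-methyl-4-[(triisopropylsilyl)ethynyl]-4,5-dihydrofuran-3-carboxylate | COC(=O)C1=C(C)O[C@@H](c2ccc(OC)c(OC)c2)[C@@H]1C#C[Si](C(C)C)(C(C)C)C(C)C
A3 | alternative 1 | (E)-3-(3,4-dimethoxyphenyl)-N-methoxy-N-methylprop-2-enamide | CON(C)C(=O)/C=C/c1ccc(OC)c(OC)c1
A4 | alternative 2 | penta-O-methyl ether of 21 | O=c1cc(OC)cc([C@@H]2c3c(cc(/C=C/c4ccc(OC)c(OC)c4)oc3=O)O[C@H]2c2ccc(OC)c(OC)c2)o1
A5 | alternative 2 | 3-[2-(3,4-dimethoxyphenyl)-2-hydroxy-1-(4-methoxy-2-oxo-2H-pyran-6-yl)ethyl]-6-[(E)-3,4-dimethoxystyryl]-4-methoxy-2H-pyran-2-one, configured as in A4 | COc1cc(/C=C/c2ccc(OC)c(OC)c2)oc(=O)c1[C@@H](c1cc(OC)cc(=O)o1)[C@@H](O)c1ccc(OC)c(OC)c1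
A6 | alternative 3 | methyl trans-2-(3,4-dimethoxyphenyl)-6-methyl-4-oxo-2,3-dihydro-4H-furo[3,2-c]pyran-3-carboxylate | COC(=O)[C@@H]1c2c(cc(C)oc2=O)O[C@H]1c1ccc(OC)c(OC)c1
A7 | alternative 3 | (2R)-2-(3,4-dimethoxyphenyl)-7-methyl-2,3-dihydropyrano[4,3-b]pyran-4,5-dione | Cc1cc2O[C@@H](c3ccc(OC)c(OC)c3)CC(=O)c2c(=O)o1
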